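Retrosynthetic plan
- The target is the 33-membered lactone of 32-hydroxydotriacontanoic acid: one unbranched ring O–C1(=O)–(CH2)31, with C1 the carbonyl carbon and C32 the OCH2 carbon, and no stereocentre.
- Cuts, in order: the eight C–H bonds on C7–C10 (back to a C7≡C8–C9≡C10 diyne); the ring bond C8–C9, an sp–sp bond between two acetylide carbons of like polarity; the ester bond C1(=O)–O; and C28–C29 of the alcohol half, after shifting its triple bond from C9≡C10 back to C29≡C30.
- Enabling feature: the ring is a plain polymethylene loop whose only functional group, the lactone C1(=O)–O–C32, lies seven bonds or more from C8 and C9. C7–C10 can therefore be carried as a linear 1,3-diyne, which a 33-membered ring holds without strain and which hydrogenation erases.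
- Forward order: acetylide alkylation (C28–C29), alkyne zipper to the chain end, esterification (C1–O), oxidative alkyne–alkyne ring closure at C8–C9 (the only ring), global hydrogenation.
- Stereochemistry: none to set; the target is achiral and fully saturated.

Key step: step 4

Remark: but-3-yn-1-ol, 1-bromoicosane and oct-7-ynoic acid are taken as commercial. Carbon numbers C1–C32 count along the acid chain from the carbonyl carbon, whereas ring locants in compound names count the ring oxygen as 1.

Step 1
Reactants: 1 but-3-yn-1-ol; 2 1-bromoicosane
Product: 5 tetracos-3-yn-1-ol, via dilithio dianion 3 (not isolated), via lithium alkoxide 4 (not isolated)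
Conditions: n-BuLi (2.1 equiv), THF/DMPU, −78 to −20 °C; then 2, −20 °C to rt; H2O
Reagents that add atoms: none
Why: In dianion 3 the acetylide carbon is far more nucleophilic than the lithium alkoxide oxygen, so SN2 displacement of the primary bromide (acetylide alkylation) should give C-alkylation only, and no stereocenter is formed.

Step 2
Reactants: 5 tetracos-3-yn-1-ol
Product: 7 tetracos-23-yn-1-ol, via dipotassium acetylide alkoxide 6 (not isolated)
Conditions: KH (5 equiv), H2N(CH2)3NH2, rt (KAPA); then 5, THF co-solvent, rt to 50 °C; H2O, 0 °C
Reagents that add atoms: none
Why: In the alkyne zipper reaction KAPA walks the triple bond along the chain by reversible propargyl/allenyl deprotonation–reprotonation until it reaches the methyl terminus, where irreversible formation of the terminal acetylide in 6 traps it; the alkoxide end offers no such sink, so only the 23-yne should result.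

Step 3
Reactants: 7 tetracos-23-yn-1-ol; 8 oct-7-ynoic acid
Product: 9 tetracos-23-yn-1-yl oct-7-ynoate
Conditions: DCC, DMAP (cat.), CH2Cl2, 0 °C to rt
Reagents that add atoms: none
Why: Steglich esterification, in which carbodiimide activation of the acid and DMAP-mediated acyl transfer to the unhindered primary alcohol should proceed cleanly while both terminal alkynes stay inert.

Step 4
Reactants: 9 tetracos-23-yn-1-yl oct-7-ynoate
Product: 11 oxacyclotritriaconta-8,10-diyn-2-one, via dicopper diacetylide 10 (not isolated)
Conditions: Cu(OAc)2 (10 equiv), pyridine/Et2O, 45 °C, 9 added by syringe pump over 24 h (final ca. 1 mM)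
Reagents that add atoms: none
Why: Each terminal alkyne, acidified by π-coordination to copper, is deprotonated by pyridine/acetate and metalated to the divalent copper acetylide 10; the two copper acetylide ends then pair and collapse, forming the C8–C9 sp–sp bond while two divalent coppers are reduced to monovalent copper. The closest known reaction type is the Eglinton variant of the Glaser oxidative coupling, used under slow addition for macrocyclic 1,3-diyne lactones. The single 33-membered ring closes end to end by joining the two sp termini of the open-chain ester; no π bond is attacked, so the exo/endo terms do not apply, and the linear C7–C10 rod is held without strain in a ring of this size. No stereocenter is created. The step needs intramolecular over intermolecular coupling, which slow addition into excess Cu(OAc)2 should secure by keeping the stationary concentration of 9 and 10 low. It also needs chemoselectivity, which the substrate provides because the two terminal C–H alkynes are the only acidic, copper-binding sites and the ester is remote and inert to pyridine.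

Step 5
Reactants: 11 oxacyclotritriaconta-8,10-diyn-2-one
Product: 12 oxacyclotritriacontan-2-one (32-dotriacontanolide)
Conditions: H2 (1 atm), 10% Pd/C, EtOAc, rt
Reagents that add atoms: none
Why: Heterogeneous catalytic hydrogenation should saturate both triple bonds (four equivalents of H2) to the C7–C10 tetramethylene unit, while the lactone, which has no allylic or benzylic C–O bond after reduction, is untouched and no stereocenter arises.

Compound list
1 | but-3-yn-1-ol | C#CCCO | starting material
2 | 1-bromoicosane | CCCCCCCCCCCCCCCCCCCCBr | starting material
3 | dilithium salt of but-3-yn-1-ol (lithium 4-lithiobut-3-yn-1-olate) | [Li]C#CCCO[Li] | intermediate (not isolated)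
4 | lithium tetracos-3-yn-1-olate | CCCCCCCCCCCCCCCCCCCCC#CCCO[Li] | intermediate (not isolated)
5 | tetracos-3-yn-1-ol | CCCCCCCCCCCCCCCCCCCCC#CCCO | intermediate
6 | dipotassium salt of tetracos-23-yn-1-ol (terminal acetylide and alkoxide) | [K]C#CCCCCCCCCCCCCCCCCCCCCCCO[K] | intermediate (not isolated)
7 | tetracos-23-yn-1-ol | C#CCCCCCCCCCCCCCCCCCCCCCCO | intermediate
8 | oct-7-ynoic acid | C#CCCCCCC(=O)O | starting material
9 | tetracos-23-yn-1-yl oct-7-ynoate | C#CCCCCCC(=O)OCCCCCCCCCCCCCCCCCCCCCCC#C | intermediate
10 | bis(acetatocopper) diacetylide of 9 (divalent copper acetylide at each chain end, pyridine ligands omitted) | CC(=O)O[Cu]C#CCCCCCC(=O)OCCCCCCCCCCCCCCCCCCCCCCC#C[Cu]OC(C)=O | intermediate (not isolated)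
11 | oxacyclotritriaconta-8,10-diyn-2-one | O=C1CCCCCC#CC#CCCCCCCCCCCCCCCCCCCCCCCO1 | intermediate
12 | oxacyclotritriacontan-2-one (32-dotriacontanolide) | O=C1CCCCCCCCCCCCCCCCCCCCCCCCCCCCCCCO1 | target

Total step count: 5. Longest linear sequence: 5 steps (1 → 5 → 7 → 9 → 11 → 12).

Steps most likely to fail

Step 4. Intermolecular oxidative coupling may outrun ring closure if the stationary concentration of the diyne ester is not kept low enough, so that chain growth and cyclic dimerization take over. The fallback sets out from 7 (with 8) and comes back to the route at 11. It forms the C8–C9 bond between two separate molecules and closes the ring at the ester instead. Alkynol 7 would be brominated at the alkyne terminus (NBS, AgNO3 cat., acetone, rt) to 24-bromotetracos-23-yn-1-ol F1. Cadiot–Chodkiewicz coupling of F1 with acid 8 (CuCl cat., NH2OH·HCl, n-BuNH2, H2O/THF, 0 °C to rt) should give only the unsymmetrical diyne, 32-hydroxydotriaconta-7,9-diynoic acid F2. Yamaguchi macrolactonization of F2 (2,4,6-trichlorobenzoyl chloride, Et3N, THF; then slow addition to DMAP in toluene, 80 °C, high dilution) would deliver 11, which is hydrogenated as in step 5.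

Step 2. The triple-bond migration over twenty positions may stall, for instance through precipitation of the long-chain potassium alkoxide, and leave positional isomers that cannot be separated. The fallback sets out from 8, with octa-1,7-diyne and 16-bromohexadecan-1-ol as further commercial materials, and comes back to the route at 12. It avoids any isomerization by taking the terminal alkyne from an α,ω-diyne, so the alcohol half carries one extra internal triple bond that the final hydrogenation removes together with the diyne. Excess octa-1,7-diyne would be monodeprotonated (n-BuLi, THF/DMPU, −78 °C) to lithium octa-1,7-diyn-1-ide F3. F3 (3 equiv, the first spent on the hydroxyl group) would be alkylated with 16-bromohexadecan-1-ol (−20 °C to rt; H2O) to tetracosa-17,23-diyn-1-ol F4. Esterification with 8 (DCC, DMAP cat., CH2Cl2) would give tetracosa-17,23-diyn-1-yl oct-7-ynoate F5. Eglinton closure under the conditions of step 4, in which only the two terminal alkynes can couple, should give oxacyclotritriaconta-8,10,16-triyn-2-one F6. Hydrogenation (H2, 10% Pd/C, EtOAc) would saturate all three triple bonds to 12.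

Step 1. The displacement may be slow because the dilithio species is sparingly soluble and aggregated and the C20 bromide is waxy, allowing dehydrobromination of the bromide to compete. The fallback sets out from 2 and comes back to the route at 5. It uses a soluble mono-acetylide for the displacement and makes the hydroxyethyl end by epoxide opening. Bromide 2 would be treated with LiC≡CH·H2NCH2CH2NH2 (DMSO, rt) to give docos-1-yne F7. Deprotonation (n-BuLi, THF/DMPU, −78 °C) to lithium docos-1-yn-1-ide F8 and opening of oxirane (−20 °C to rt; H2O) should furnish 5 by C–C bond formation two carbons from the hydroxyl group.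

Further compounds
F1 | step 4 | 24-bromotetracos-23-yn-1-ol | BrC#CCCCCCCCCCCCCCCCCCCCCCCO
F2 | step 4 | 32-hydroxydotriaconta-7,9-diynoic acid | OC(=O)CCCCCC#CC#CCCCCCCCCCCCCCCCCCCCCCCO
F3 | step 2 | lithium octa-1,7-diyn-1-ide | [Li]C#CCCCCC#C
F4 | step 2 | tetracosa-17,23-diyn-1-ol | C#CCCCCC#CCCCCCCCCCCCCCCCCO
F5 | step 2 | tetracosa-17,23-diyn-1-yl oct-7-ynoate | C#CCCCCCC(=O)OCCCCCCCCCCCCCCCCC#CCCCCC#C
F6 | step 2 | oxacyclotritriaconta-8,10,16-triyn-2-one | O=C1CCCCCC#CC#CCCCCC#CCCCCCCCCCCCCCCCCO1
F7 | step 1 | docos-1-yne | C#CCCCCCCCCCCCCCCCCCCCC
F8 | step 1 | lithium docos-1-yn-1-ide | [Li]C#CCCCCCCCCCCCCCCCCCCCC
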